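**Retrosynthetic overview**

- The target is the (2R,3S) enantiomer, with a (Z)-feruloyl ester on the 3-hydroxypropyl oxygen and an (E)-p-coumaroyl ester on the C3 hydroxymethyl oxygen. Both esters are cut by Mitsunobu esterification with the free phenolic acids, the unbranched side-chain alcohol first.
- Enabling feature: in the dihydrofuran ring (O1, C2, C3, C3a, C7a), C3 carries a one-carbon branch (the CH2O carbon) next to the aromatic carbon C3a. Reconnecting C3a to that branch carbon gives the six-membered pyranone ring (O1, C2, C3, C4, C4a, C8a) of a 2-arylchroman-4-one, so the five-membered ring is made by oxidative 1,2-aryl-shift ring contraction, which expels C4 as an ester carbon and sets C3 trans to C2.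
- The (2R)-flavanone comes from a 6,8-disubstituted chromone and an arylboronic acid by asymmetric conjugate addition (sets C2); the chromone comes from methyl dihydroferulate by Fries acylation and enaminone cyclization.
- Ring order: both benzene rings are bought, the pyranone ring is closed first and then contracted to the dihydrofuran. A pivalate on ring B and a methyl ester in the side chain serve the contraction and are cleared together with the new ester in one hydride reduction.

Key step: step 5

Remark: the (S) ligand of the conjugate addition is assigned by analogy with its facial preference on cyclic enones; should it deliver the (2S) flavanone, the (R) ligand is used instead.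

**Route**

Step 1
Reactants: 1 methyl 3-(4-hydroxy-3-methoxyphenyl)propanoate
Product: 3 methyl 3-(3-acetyl-4-hydroxy-5-methoxyphenyl)propanoate, via aryl acetate 2 (not isolated)
Conditions: Ac2O (1.3 equiv), BF3·OEt2 (3 equiv), 90 °C; then aq. NaOAc, 50 °C
Reagents that add atoms: acetic anhydride CC(=O)OC(C)=O
Why: O-acetylation followed by BF3-promoted Fries rearrangement, in which the blocked para position leaves only the free position ortho to the phenol oxygen for the acetyl group, where the product is held as a difluoroboron chelate until work-up.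

Step 2
Reactants: 3 methyl 3-(3-acetyl-4-hydroxy-5-methoxyphenyl)propanoate
Product: 5 methyl 3-(8-methoxy-4-oxo-4H-chromen-6-yl)propanoate, via enaminone 4 (not isolated)
Conditions: Me2NCH(OMe)2 (2 equiv), toluene, 100 °C; then conc. HCl, CH2Cl2, rt
Reagents that add atoms: N,N-dimethylformamide dimethyl acetal COC(OC)N(C)C
Why: enaminone formation at the methyl ketone and acid-promoted cyclization with loss of dimethylamine (the standard enaminone route to 2,3-unsubstituted chromones), the ester α-methylene being too weakly acidic to condense.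

Step 3
Reactants: 6 (4-hydroxy-3-methoxyphenyl)boronic acid
Product: 7 [3-methoxy-4-(pivaloyloxy)phenyl]boronic acid
Conditions: t-BuCOCl (1.1 equiv), pyridine, CH2Cl2, 0 °C to rt; aq. HCl work-up
Reagents that add atoms: pivaloyl chloride CC(C)(C)C(Cl)=O
Why: chemoselective O-acylation of the phenol (ester formation with an acid chloride), any mixed boron acyl species being hydrolysed in the work-up; the pivalate is chosen to make ring B electron-poorer for step 5.

Step 4
Reactants: 5 methyl 3-(8-methoxy-4-oxo-4H-chromen-6-yl)propanoate; 7 [3-methoxy-4-(pivaloyloxy)phenyl]boronic acid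
Product: 8 methyl 3-[(2R)-8-methoxy-2-[3-methoxy-4-(pivaloyloxy)phenyl]-4-oxochroman-6-yl]propanoate
Conditions: Pd(OCOCF3)2 (5 mol %), (S)-t-BuPyOX (6 mol %), NH4PF6 (30 mol %), H2O (5 equiv), ClCH2CH2Cl, 60 °C
Reagents that add atoms: none
Why: asymmetric conjugate addition of an arylboronic acid to a chromone under a cationic divalent palladium pyridine-oxazoline catalyst (transmetalation, enantio-determining carbopalladation of C2=C3, protonolysis of the palladium enolate), the ligand shielding one face so that C2 is set as R, while the non-basic medium keeps the flavanone from opening to the chalcone.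

Step 5
Reactants: 8 methyl 3-[(2R)-8-methoxy-2-[3-methoxy-4-(pivaloyloxy)phenyl]-4-oxochroman-6-yl]propanoate
Product: 11 methyl (2R,3R)-7-methoxy-2-[3-methoxy-4-(pivaloyloxy)phenyl]-5-(3-methoxy-3-oxopropyl)-2,3-dihydro-1-benzofuran-3-carboxylate, via enol ether 9 (not isolated), via alkyliodane 10 (not isolated)
Conditions: PhI(OAc)2 (1.2 equiv), conc. H2SO4 (cat.), HC(OMe)3, 0 °C to rt; then aq. NaHCO3
Reagents that add atoms: trimethyl orthoformate COC(OC)OC
Why: The orthoformate and acid turn the ketone into its dimethyl ketal and enol ether 9, PhI(OAc)2 adds to C3 of 9 anti to the C2 aryl group and methanol adds to C4 to give the trans alkyliodane 10, and loss of iodobenzene is coupled to a 1,2-shift of the ring A carbon C4a from C4 to C3, the cation left at C4 being held by its two methoxy groups and ending as the methyl ester. This is the known oxidative ring contraction of flavanones to methyl trans-2-aryl-2,3-dihydrobenzofuran-3-carboxylates with trivalent iodine in trimethyl orthoformate. The five-membered ring (O1, C2, C3, C3a, C7a) is closed by this suprafacial 1,2-aryl shift through a phenonium-like bridged transition state, which turns the six-membered pyranone ring into the dihydrofuran and expels the former C4 as the exocyclic carboxyl carbon. The new stereocentre C3 is controlled by C2: iodine enters trans to the aryl group and is displaced with inversion, so the ester ends trans to the aryl group, which is also the thermodynamically favoured arrangement of this epimerisable centre, and C2 is not touched. The step needs migration of C4a in preference to migration of ring B from C2 (isoflavone pathway) and to methoxylation or dehydrogenation at C3, and it needs C2 to keep its configuration in acid; the ortho oxygen O1 activates C4a as the migrating carbon, the pivalate makes ring B a poor migrating group and a poor stabiliser of a cation at C2, and ketal formation removes the carbonyl group that a retro-oxa-Michael opening would require.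

Step 6
Reactants: 11 methyl (2R,3R)-7-methoxy-2-[3-methoxy-4-(pivaloyloxy)phenyl]-5-(3-methoxy-3-oxopropyl)-2,3-dihydro-1-benzofuran-3-carboxylate
Product: 12 4-[(2R,3S)-3-(hydroxymethyl)-5-(3-hydroxypropyl)-7-methoxy-2,3-dihydro-1-benzofuran-2-yl]-2-methoxyphenol
Conditions: LiAlH4 (5 equiv), THF, 0 °C to rt; aq. KNaC4H4O6 (potassium sodium tartrate) work-up
Reagents that add atoms: none
Why: hydride reduction of both methyl esters to primary alcohols with concurrent reductive cleavage of the aryl pivalate, so that one operation unmasks all three hydroxyl groups without touching either stereocentre (the C3 label changes from R to S only because CH2OH ranks below C2).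

Step 7
Reactants: 13 vanillin (4-hydroxy-3-methoxybenzaldehyde)
Product: 14 4-(tert-butyldimethylsilyloxy)-3-methoxybenzaldehyde
Conditions: TBSCl (1.1 equiv), imidazole (2 equiv), DMF, rt
Reagents that add atoms: tert-butyldimethylsilyl chloride CC(C)(C)[Si](C)(C)Cl
Why: standard silylation of a phenol, which keeps the aldehyde electrophilic under the strongly basic olefination that follows.

Step 8
Reactants: 14 4-(tert-butyldimethylsilyloxy)-3-methoxybenzaldehyde; 15 methyl bis(2,2,2-trifluoroethyl)phosphonoacetate
Product: 16 methyl (2Z)-3-[4-(tert-butyldimethylsilyloxy)-3-methoxyphenyl]prop-2-enoate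
Conditions: KN(SiMe3)2, 18-crown-6, THF, −78 °C
Reagents that add atoms: none
Why: Still–Gennari olefination, in which the electron-poor trifluoroethyl phosphonate makes elimination from the kinetically formed adduct faster than its equilibration and so gives the Z alkene.

Step 9
Reactants: 16 methyl (2Z)-3-[4-(tert-butyldimethylsilyloxy)-3-methoxyphenyl]prop-2-enoate
Product: 17 (2Z)-3-(4-hydroxy-3-methoxyphenyl)prop-2-enoic acid ((Z)-ferulic acid)
Conditions: LiOH (4 equiv), THF/MeOH/H2O, 0 °C to rt, dark; then aq. HCl to pH 3, 0 °C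
Reagents that add atoms: lithium hydroxide [Li+].[OH-]
Why: saponification of the methyl ester with concurrent cleavage of the aryl silyl ether by hydroxide, run cold and in the dark so that the Z geometry should be kept.

Step 10
Reactants: 12 4-[(2R,3S)-3-(hydroxymethyl)-5-(3-hydroxypropyl)-7-methoxy-2,3-dihydro-1-benzofuran-2-yl]-2-methoxyphenol; 17 (Z)-ferulic acid
Product: 18 3-[(2R,3S)-2-(4-hydroxy-3-methoxyphenyl)-3-(hydroxymethyl)-7-methoxy-2,3-dihydro-1-benzofuran-5-yl]propyl (2Z)-3-(4-hydroxy-3-methoxyphenyl)prop-2-enoate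
Conditions: 17 (1.0 equiv), PPh3 (1.1 equiv), DIAD (1.1 equiv, slow addition), THF, −20 to 0 °C, dark
Reagents that add atoms: none
Why: Mitsunobu esterification, in which the carboxylate displaces the alkoxyphosphonium group by SN2, so the unbranched 3-hydroxypropyl carbinol should react well ahead of the β-branched C3 hydroxymethyl group, the phenols are too weakly acidic to compete with the acid, and the Z acid is never turned into an acyl electrophile.

Step 11
Reactants: 18 mono (Z)-feruloyl ester; 19 (2E)-3-(4-hydroxyphenyl)prop-2-enoic acid ((E)-p-coumaric acid)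
Product: 20 3-[(2R,3S)-3-({[(2E)-3-(4-hydroxyphenyl)prop-2-enoyl]oxy}methyl)-2-(4-hydroxy-3-methoxyphenyl)-7-methoxy-2,3-dihydro-1-benzofuran-5-yl]propyl (2Z)-3-(4-hydroxy-3-methoxyphenyl)prop-2-enoate (target)
Conditions: 19 (1.5 equiv), PPh3 (1.6 equiv), DIAD (1.6 equiv), THF, 0 °C to rt, dark
Reagents that add atoms: none
Why: second Mitsunobu esterification at the remaining primary alcohol, chemoselective for the carboxylic acid over the three free phenols and not involving the stereocentres or either alkene.

**Compound list**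

1 | methyl 3-(4-hydroxy-3-methoxyphenyl)propanoate | COC(=O)CCc1ccc(O)c(OC)c1 | starting material
2 | methyl 3-(4-acetoxy-3-methoxyphenyl)propanoate | COC(=O)CCc1ccc(OC(C)=O)c(OC)c1 | intermediate
3 | methyl 3-(3-acetyl-4-hydroxy-5-methoxyphenyl)propanoate | COC(=O)CCc1cc(OC)c(O)c(C(C)=O)c1 | intermediate
4 | methyl 3-{3-[(2E)-3-(dimethylamino)prop-2-enoyl]-4-hydroxy-5-methoxyphenyl}propanoate | COC(=O)CCc1cc(OC)c(O)c(C(=O)/C=C/N(C)C)c1 | intermediate
5 | methyl 3-(8-methoxy-4-oxo-4H-chromen-6-yl)propanoate | COC(=O)CCc1cc(OC)c2occc(=O)c2c1 | intermediate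
6 | (4-hydroxy-3-methoxyphenyl)boronic acid | COc1cc(B(O)O)ccc1O | starting material
7 | [3-methoxy-4-(pivaloyloxy)phenyl]boronic acid | COc1cc(B(O)O)ccc1OC(=O)C(C)(C)C | intermediate
8 | methyl 3-[(2R)-8-methoxy-2-[3-methoxy-4-(pivaloyloxy)phenyl]-4-oxochroman-6-yl]propanoate | COC(=O)CCc1cc(OC)c2O[C@@H](c3ccc(OC(=O)C(C)(C)C)c(OC)c3)CC(=O)c2c1 | intermediate
9 | methyl 3-[(2R)-4,8-dimethoxy-2-[3-methoxy-4-(pivaloyloxy)phenyl]-2H-chromen-6-yl]propanoate | COC(=O)CCc1cc(OC)c2O[C@@H](c3ccc(OC(=O)C(C)(C)C)c(OC)c3)C=C(OC)c2c1 | intermediate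
10 | methyl 3-[(2S,3S)-3-[acetoxy(phenyl)-λ3-iodanyl]-4,4,8-trimethoxy-2-[3-methoxy-4-(pivaloyloxy)phenyl]chroman-6-yl]propanoate (2,3-trans; same arrangement at C2 as in 8, label changed by the iodine) | COC(=O)CCc1cc(OC)c2O[C@@H](c3ccc(OC(=O)C(C)(C)C)c(OC)c3)[C@H](I(OC(C)=O)c3ccccc3)C(OC)(OC)c2c1 | intermediate
11 | methyl (2R,3R)-7-methoxy-2-[3-methoxy-4-(pivaloyloxy)phenyl]-5-(3-methoxy-3-oxopropyl)-2,3-dihydro-1-benzofuran-3-carboxylate (2,3-trans) | COC(=O)CCc1cc(OC)c2O[C@@H](c3ccc(OC(=O)C(C)(C)C)c(OC)c3)[C@H](C(=O)OC)c2c1 | intermediate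
12 | 4-[(2R,3S)-3-(hydroxymethyl)-5-(3-hydroxypropyl)-7-methoxy-2,3-dihydro-1-benzofuran-2-yl]-2-methoxyphenol | OCCCc1cc(OC)c2O[C@@H](c3ccc(O)c(OC)c3)[C@H](CO)c2c1 | intermediate
13 | vanillin | COc1cc(C=O)ccc1O | starting material
14 | 4-(tert-butyldimethylsilyloxy)-3-methoxybenzaldehyde | COc1cc(C=O)ccc1O[Si](C)(C)C(C)(C)C | intermediate
15 | methyl bis(2,2,2-trifluoroethyl)phosphonoacetate | COC(=O)CP(=O)(OCC(F)(F)F)OCC(F)(F)F | starting material
16 | methyl (2Z)-3-[4-(tert-butyldimethylsilyloxy)-3-methoxyphenyl]prop-2-enoate | COC(=O)/C=C\c1ccc(O[Si](C)(C)C(C)(C)C)c(OC)c1 | intermediate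
17 | (2Z)-3-(4-hydroxy-3-methoxyphenyl)prop-2-enoic acid | COc1cc(/C=C\C(=O)O)ccc1O | intermediate
18 | 3-[(2R,3S)-2-(4-hydroxy-3-methoxyphenyl)-3-(hydroxymethyl)-7-methoxy-2,3-dihydro-1-benzofuran-5-yl]propyl (2Z)-3-(4-hydroxy-3-methoxyphenyl)prop-2-enoate | COc1cc(/C=C\C(=O)OCCCc2cc(OC)c3O[C@@H](c4ccc(O)c(OC)c4)[C@H](CO)c3c2)ccc1O | intermediate
19 | (2E)-3-(4-hydroxyphenyl)prop-2-enoic acid | OC(=O)/C=C/c1ccc(O)cc1 | starting material
20 | 3-[(2R,3S)-3-({[(2E)-3-(4-hydroxyphenyl)prop-2-enoyl]oxy}methyl)-2-(4-hydroxy-3-methoxyphenyl)-7-methoxy-2,3-dihydro-1-benzofuran-5-yl]propyl (2Z)-3-(4-hydroxy-3-methoxyphenyl)prop-2-enoate | COc1cc(/C=C\C(=O)OCCCc2cc(OC)c3c(c2)[C@@H](COC(=O)/C=C/c2ccc(O)cc2)[C@H](c2ccc(O)c(OC)c2)O3)ccc1O | target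

**Summary**

Total step count: 11. Longest linear sequence: 7 steps (steps 1, 2, 4, 5, 6, 10, 11).

**Steps most likely to fail**

Step 5 may fail through migration of ring B instead of ring A, through capture of the iodane by methanol at C3, or through acid-induced ring opening that erodes the configuration at C2. The fallback is a Wolff ring contraction that sets out from 8 and returns at 11. LiN(SiMe3)2, THF, −78 °C, then CF3CO2CH2CF3 would give the 3-trifluoroacetyl flavanone F1. MsN3, Et3N, H2O, MeCN would transfer the diazo group with loss of the trifluoroacetyl group and give the 3-diazoflavanone F2. Irradiation at 350 nm in MeOH/THF would induce the Wolff rearrangement, in which C4a again moves from C4 to C3 and the ring-contracted ketene is trapped by methanol, probably first as the cis ester F3. DBU (cat.), toluene, rt would then epimerise C3 to the trans ester 11.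

Step 10 may fail through insufficient discrimination between the two primary hydroxyl groups, leading to double esterification, or through slow geometric isomerisation of the Z acid in a sluggish reaction. The fallback uses temporary protection and the reversed order of esterification; it sets out from 12 and returns at 20. Ph3CCl, pyridine, DMAP (cat.), CH2Cl2, 0 °C to rt should tritylate only the unhindered 3-hydroxypropyl oxygen and give the trityl ether F4. Mitsunobu esterification of F4 with 19 (PPh3, DIAD, THF) would give the trityl-protected coumarate F5. Camphorsulfonic acid (cat.), MeOH/CH2Cl2, 0 °C would remove the trityl group and give the hydroxy coumarate F6. A final Mitsunobu esterification of F6 with 17 in the dark would give 20, with the Z ester introduced last.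

Step 4 may fail through slow carbopalladation of this electron-rich chromone, so that protodeboronation of 7 wins, or through incomplete facial selectivity. The fallback is a racemic addition followed by kinetic resolution; it sets out from 5 and 7 and returns at 8. Pd(OCOCF3)2, 2,2'-bipyridine, NH4PF6, H2O, ClCH2CH2Cl, 60 °C would give the racemic flavanone F7. Asymmetric transfer hydrogenation with RuCl(p-cymene)[(S,S)-TsDPEN] in the HCO2H/Et3N azeotrope, stopped near half conversion, should reduce the (2S) enantiomer to the cis flavan-4-ol F8 and leave the (2R) ketone 8, which is separated by chromatography.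

Further compounds
F1 | step 5 | methyl 3-[(2R)-8-methoxy-2-[3-methoxy-4-(pivaloyloxy)phenyl]-4-oxo-3-(trifluoroacetyl)chroman-6-yl]propanoate (C3 enolisable, not assigned) | COC(=O)CCc1cc(OC)c2O[C@@H](c3ccc(OC(=O)C(C)(C)C)c(OC)c3)C(C(=O)C(F)(F)F)C(=O)c2c1
F2 | step 5 | methyl 3-[(2S)-3-diazo-8-methoxy-2-[3-methoxy-4-(pivaloyloxy)phenyl]-4-oxochroman-6-yl]propanoate (same arrangement at C2 as in 8) | COC(=O)CCc1cc(OC)c2O[C@@H](c3ccc(OC(=O)C(C)(C)C)c(OC)c3)C(=[N+]=[N-])C(=O)c2c1
F3 | step 5 | methyl (2R,3S)-7-methoxy-2-[3-methoxy-4-(pivaloyloxy)phenyl]-5-(3-methoxy-3-oxopropyl)-2,3-dihydro-1-benzofuran-3-carboxylate (2,3-cis) | COC(=O)CCc1cc(OC)c2O[C@@H](c3ccc(OC(=O)C(C)(C)C)c(OC)c3)[C@@H](C(=O)OC)c2c1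
F4 | step 10 | 4-[(2R,3S)-3-(hydroxymethyl)-7-methoxy-5-[3-(trityloxy)propyl]-2,3-dihydro-1-benzofuran-2-yl]-2-methoxyphenol | C(c1ccccc1)(c1ccccc1)(c1ccccc1)OCCCc1cc(OC)c2O[C@@H](c3ccc(O)c(OC)c3)[C@H](CO)c2c1
F5 | step 10 | [(2R,3S)-2-(4-hydroxy-3-methoxyphenyl)-7-methoxy-5-[3-(trityloxy)propyl]-2,3-dihydro-1-benzofuran-3-yl]methyl (2E)-3-(4-hydroxyphenyl)prop-2-enoate | C(c1ccccc1)(c1ccccc1)(c1ccccc1)OCCCc1cc(OC)c2O[C@@H](c3ccc(O)c(OC)c3)[C@H](COC(=O)/C=C/c3ccc(O)cc3)c2c1
F6 | step 10 | [(2R,3S)-2-(4-hydroxy-3-methoxyphenyl)-5-(3-hydroxypropyl)-7-methoxy-2,3-dihydro-1-benzofuran-3-yl]methyl (2E)-3-(4-hydroxyphenyl)prop-2-enoate | OCCCc1cc(OC)c2O[C@@H](c3ccc(O)c(OC)c3)[C@H](COC(=O)/C=C/c3ccc(O)cc3)c2c1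
F7 | step 4 | methyl 3-[8-methoxy-2-[3-methoxy-4-(pivaloyloxy)phenyl]-4-oxochroman-6-yl]propanoate (racemate) | COC(=O)CCc1cc(OC)c2OC(c3ccc(OC(=O)C(C)(C)C)c(OC)c3)CC(=O)c2c1
F8 | step 4 | methyl 3-[(2S,4S)-4-hydroxy-8-methoxy-2-[3-methoxy-4-(pivaloyloxy)phenyl]chroman-6-yl]propanoate (2,4-cis) | COC(=O)CCc1cc(OC)c2O[C@H](c3ccc(OC(=O)C(C)(C)C)c(OC)c3)C[C@H](O)c2c1
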